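**Retrosynthetic overview**
1. Building blocks: (E)-3,4-dimethoxycinnamic acid 1 and 5,6-dihydropyridin-2(1H)-one 2; both six-membered lactam rings of the target are bought intact.
2. Imide C–N disconnection: 1, activated as acid chloride 3, and 2, as lithium lactamate 4, give the monomeric N-cinnamoyl dihydropyridinone 5.
3. Cyclobutane disconnection: both ring C–C bonds joining the two cinnamoyl units of target 6 are cut together. 6 is the head-to-tail [2+2] photodimer of two molecules of 5, formed in the crystal as the last step, as in the presumed biogenesis.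
4. Ring order: lactam rings (purchased) first, cyclobutane last; all four stereocentres are set in that one step.

Assumption: the SMILES encodes the 1α,2α,3β,4β (α-truxillic; r-1,c-2,t-3,t-4) cyclobutane, which has a centre of inversion and is meso, so there is no enantiomer to select and only relative configuration has to be controlled.

**Route**

Step 1
Reactants: 1 (E)-3-(3,4-dimethoxyphenyl)prop-2-enoic acid (3,4-dimethoxycinnamic acid); 2 5,6-dihydropyridin-2(1H)-one
Product: 5 (E)-1-[3-(3,4-dimethoxyphenyl)prop-2-enoyl]-5,6-dihydropyridin-2(1H)-one, via acid chloride 3 (not isolated), via lithium lactamate 4 (not isolated)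
Conditions: 1, (COCl)2 (1.3 equiv), DMF (cat.), CH2Cl2, 0 °C → rt, evaporate (PhMe chase); separately 2 (1.0 equiv), LiN(SiMe3)2 (1.05 equiv), THF, −78 °C, 30 min; add 3 (1.1 equiv) in THF, −78 → −40 °C, 1 h; aq. NH4Cl
Reagents that add atoms: none
Why: DMF-catalysed (Vilsmeier-type) acid chloride formation followed by nucleophilic acyl substitution (N-acylation) by the lithiated lactam, whose nitrogen anion attacks the acyl chloride at −78 °C far faster than it adds in conjugate fashion to either enone; the E double bond is untouched and no stereocentre is formed.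

Step 2
Reactants: 5 (E)-1-[3-(3,4-dimethoxyphenyl)prop-2-enoyl]-5,6-dihydropyridin-2(1H)-one (two molecules)
Product: 6 1,1'-{[(1α,2α,3β,4β)-2,4-bis(3,4-dimethoxyphenyl)cyclobutane-1,3-diyl]dicarbonyl}bis(5,6-dihydropyridin-2(1H)-one) (meso; the two aryl groups are trans to each other, the two acyl groups are trans to each other, and each acyl group is cis to one neighbouring aryl and trans to the other)
Conditions: finely ground crystals of 5 (crystal form screened from EtOAc/hexane, EtOH, MeCN), thin layer between Pyrex plates or stirred suspension in H2O, hν 350–365 nm, 5–10 °C, 24–72 h, regrind at intervals; SiO2 chromatography, recrystallise; recycle unreacted 5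
Reagents that add atoms: none
Why: Proposed new method: topochemical [2+2] photocycloaddition of the intact imide in its crystal — the veratryl donor of one molecule is expected to stack over the electron-poor acyl-imide of an inversion-related neighbour (the antiparallel α-type packing of the photoactive crystal form of 3,4-dimethoxycinnamic acid), placing the two cinnamoyl C=C bonds parallel and under 4.2 Å apart, so that excitation of the cinnamoyl chromophore at 350–365 nm (where the lactam enone and the product are essentially transparent) closes both C–C bonds with minimal atomic motion and no by-product; suprafacial addition keeps aryl and carbonyl trans within each former E-alkene and the inversion-related approach places each carbonyl cis to the aryl of the partner, which is exactly the 1α,2α,3β,4β meso array with all four stereocentres set at once; closest known reaction type: Schmidt-type solid-state photodimerisation of α-packed trans-cinnamic acids and cinnamamides to α-truxillic derivatives.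

**Compound list**
1 | (E)-3-(3,4-dimethoxyphenyl)prop-2-enoic acid (3,4-dimethoxycinnamic acid) | COc1ccc(/C=C/C(=O)O)cc1OC | starting material
2 | 5,6-dihydropyridin-2(1H)-one | O=C1C=CCCN1 | starting material
3 | (E)-3-(3,4-dimethoxyphenyl)prop-2-enoyl chloride | COc1ccc(/C=C/C(=O)Cl)cc1OC | intermediate
4 | lithium 2-oxo-5,6-dihydro-2H-pyridin-1-ide (N-lithiated 2) | O=C1C=CCC[N-]1.[Li+] | intermediate
5 | (E)-1-[3-(3,4-dimethoxyphenyl)prop-2-enoyl]-5,6-dihydropyridin-2(1H)-one | COc1ccc(/C=C/C(=O)N2CCC=CC2=O)cc1OC | intermediate
6 | 1,1'-{[(1α,2α,3β,4β)-2,4-bis(3,4-dimethoxyphenyl)cyclobutane-1,3-diyl]dicarbonyl}bis(5,6-dihydropyridin-2(1H)-one), CNP0199212.1 | COc1ccc([C@H]2[C@H](C(=O)N3CCC=CC3=O)[C@H](c3ccc(OC)c(OC)c3)[C@H]2C(=O)N2CCC=CC2=O)cc1OC | target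

**Totals**
Total step count: 2. Longest linear sequence: 2 steps (1 → 5 → 6).

**Steps most likely to fail** (the route has only two steps, so both are ranked, the riskier first; there is no third)

1. Step 2. The crystals of 5 may be photostable (alkene separation above 4.2 Å), may pack head-to-head and give the β-truxinic isomer, or may react through the lactam C=C. The fallback sets out from 1 and comes back to the route at 6. It moves the cycloaddition to the acid stage, where the crystal chemistry is established. Crystalline 1 (photoactive centrosymmetric form, from AcOH) is irradiated as a solid (350 nm, aqueous suspension) to give (1α,2α,3β,4β)-2,4-bis(3,4-dimethoxyphenyl)cyclobutane-1,3-dicarboxylic acid F1. Treatment with (COCl)2 and cat. DMF in CH2Cl2 gives (1α,2α,3β,4β)-2,4-bis(3,4-dimethoxyphenyl)cyclobutane-1,3-dicarbonyl dichloride F2. F2 then acylates 2.2 equiv of lithium lactamate 4 (from 2 and LiN(SiMe3)2, THF, −78 °C) to give 6. The short, cold acylation without excess base leaves the carbonyl-bearing stereocentres unepimerised.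

2. Step 1. N-Acylation of the unsaturated lactam can be low-yielding through conjugate addition of 4 to 3 or to 5, γ-deprotonation of 2, or imide cleavage on work-up. The fallback sets out from acid chloride 3 and comes back to the route at 5. It builds the lactam ring after the imide, by ring-closing metathesis. 3 is treated with but-3-en-1-amine (aq. NaOH/CH2Cl2, 0 °C) to give (E)-N-(but-3-en-1-yl)-3-(3,4-dimethoxyphenyl)prop-2-enamide F3. Deprotonation with LiN(SiMe3)2 (THF, −78 °C) gives lithium (E)-(but-3-en-1-yl)[3-(3,4-dimethoxyphenyl)prop-2-enoyl]azanide F4, which is acylated with acryloyl chloride to give (E)-N-(but-3-en-1-yl)-3-(3,4-dimethoxyphenyl)-N-(prop-2-enoyl)prop-2-enamide F5. Ring closure with second-generation Grubbs catalyst RuCl2(=CHPh)(H2IMes)(PCy3) (5 mol %, CH2Cl2, 40 °C) then gives 5. The terminal butenyl alkene initiates, and the monosubstituted acryloyl alkene cyclises faster than the 1,2-disubstituted cinnamoyl alkene.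

**Further compounds**
F1 | step 2 | (1α,2α,3β,4β)-2,4-bis(3,4-dimethoxyphenyl)cyclobutane-1,3-dicarboxylic acid | COc1ccc([C@H]2[C@H](C(=O)O)[C@H](c3ccc(OC)c(OC)c3)[C@H]2C(=O)O)cc1OC
F2 | step 2 | (1α,2α,3β,4β)-2,4-bis(3,4-dimethoxyphenyl)cyclobutane-1,3-dicarbonyl dichloride | COc1ccc([C@H]2[C@H](C(=O)Cl)[C@H](c3ccc(OC)c(OC)c3)[C@H]2C(=O)Cl)cc1OC
F3 | step 1 | (E)-N-(but-3-en-1-yl)-3-(3,4-dimethoxyphenyl)prop-2-enamide | COc1ccc(/C=C/C(=O)NCCC=C)cc1OC
F4 | step 1 | lithium (E)-(but-3-en-1-yl)[3-(3,4-dimethoxyphenyl)prop-2-enoyl]azanide (N-lithiated F3) | COc1ccc(/C=C/C(=O)[N-]CCC=C)cc1OC.[Li+]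
F5 | step 1 | (E)-N-(but-3-en-1-yl)-3-(3,4-dimethoxyphenyl)-N-(prop-2-enoyl)prop-2-enamide | COc1ccc(/C=C/C(=O)N(CCC=C)C(=O)C=C)cc1OC
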